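(The data were generated by integration with constants of no real substance, and the scatter is random.)

4 questions stood on elm, ash and birch. On the list of suspects X takes up L stepwise to E, Z and Q, each step releasing J, and E meets G to give D.

| flask | X | L | G | remark | time |
|---|---|---|---|---|---|
| grey | 0.14 M | 0.071 M | 0.14 M | run made earlier |  |
| blue | 0.14 M | 0.38 M | 0.14 M | run made earlier |  |
| elm | 0.14 M | 0.168 M | 0.140 M |  | 2.5 h |
| ash | 0.14 M | 0.140 M | 0.140 M |  | 2.5 h |
| birch | 0.14 M | 0.560 M | 0.140 M |  | 2.5 h |

| run | time / min | E / % | Z / % |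
|---|---|---|---|
| grey | 8.00 | 5.0 | 0.4 |
| grey | 15.0 | 6.5 | 0.3 |
| grey | 25.0 | 6.9 | 0.9 |
| grey | 40.0 | 5.9 | 0.6 |
| grey | 60.0 | 4.7 | 1.6 |
| grey | 120 | 2.9 | 1.0 |
| blue | 8.00 | 19.9 | 3.3 |
| blue | 20.0 | 20.8 | 7.1 |
| blue | 40.0 | 13.2 | 10.5 |
| blue | 60.0 | 8.6 | 12.7 |
| blue | 80.0 | 5.7 | 14.1 |
| blue | 120 | 3.0 | 15.7 |

(standard deviation of a reading: 0.3 percentage points)

1. which of these holds the largest part of the X at the end of elm (E / Z / X / Q)
2. which of these holds the largest part of the X at the end of ash (E / Z / X / Q)
3. which of these holds the largest part of the X at the end of birch (E / Z / X / Q)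
4. E at the end of elm, in percent of the X charged

- on the list of suspects stand: X + L <-> J + E; E + L <-> J + Z; Z + L <-> J + Q; E + G -> D

I set the runs on a ladder of times. On the lowest rung E was still filling: it peaked, as read, near 20.0 min in blue and 25.0 min in grey. Next came the tail. Between 40.0 min and 120 min grey gave 78.1 min and blue 37.4 min for the tail half-life h, the time in which E halves past its peak; blue's was shorter. The top rung was the asked time, 150 min, longer than either.

Elm's L lay nearer grey's than blue's, so I took grey's h and counted 1.92 half-lives. I assumed X fell with E, which put my estimate of X at 26.4%, more than the 15.7% of Z read in blue at 120 min. So I called X for elm, and for ash, which has less L. Birch on blue's h counted 4.01 half-lives, which put my estimate of X at 6.22%, below that Z, so I called X beaten there and left open whether by Z or Q, since Q was never read. For E in elm I interpolated the peak linearly in L, 11.3%, and halved it by h from 25.0 min onward: 3.71%.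

The forecast gave X for elm, X for ash, Z for birch where I had left Z or Q open, and E 3.6% (2.6% to 4.9%) against my 3.71%, reasoning that “Birch has abundant L, so X is depleted and Z leads”.

    X + L ⇌ J + E (K = 5.70, k = 0.00230 M⁻¹ s⁻¹)
    E + L ⇌ J + Z (K = 19.0, k = 0.00180 M⁻¹ s⁻¹)
    Z + L ⇌ J + Q (K = 1.10, k = 0.00460 M⁻¹ s⁻¹)
    E + G → D (k = 0.00950 M⁻¹ s⁻¹)

Elm held X 22.8% and E 4.29%, ash held X 30.4%, and birch held Q 25.8% ahead of Z 17.1%. At the asked time elm's E was formed, each step taken net, at 0.814 of the rate of its loss, not far from a quasi-steady state. Carrying elm's 4.29% back by h over 90.0 min gives 9.54% at 1.0 h; the same flask read then held E 9.17%.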